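**Assumption:** the SMILES is taken literally: 3R, 11R, 12R, 13S, 4E,6E,8E, 14Z (C13 and C16 cis), free hydroquinone. Ansamycin numbering is used: C1 amide carbonyl, C3 methoxy carbon, C4–C9 triene, C11 and C13 carbinols, C12 methyl carbon, C14=C15 trisubstituted alkene, C17 benzylic carbon.

## Retrosynthetic overview

1. Target ⇐ quinone ⇐ hydroquinone dimethyl ether; the 21-membered macrolactam is the only ring formed (the benzene ring is bought) and is closed late by a double Stille coupling of a bis(E-vinyl iodide) with (E)-1,2-bis(tributylstannyl)ethene (C5–C6 and C7–C8).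
2. Bis-iodide ⇐ amide bond between an aniline (arene plus C9–C17) and (3R,4E)-5-iodo-3-methoxypent-4-enoic acid (from dimethyl (R)-malate), then Takai iodo-olefination at C9.
3. C9–C11 ⇐ crossed Claisen condensation of a Weinreb amide with tert-butyl acetate, then hydroxyl-directed 1,3-anti reduction (sets C11).
4. Key bond C12–C13 ⇐ intermolecular Evans syn aldol of (Z)-5-aryl-2-methylpent-2-enal with (S)-4-benzyl-3-propionyloxazolidin-2-one (sets C12 and C13).
5. Z-enal ⇐ 2-hydroxy-5-methoxybenzaldehyde by nitration, methylation, Wittig, alkene hydrogenation and Still–Gennari olefination (sets 14Z).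

## Route

**Step 1**
Reactants: 1 2-hydroxy-5-methoxybenzaldehyde
Product: 2 2-hydroxy-5-methoxy-3-nitrobenzaldehyde
Conditions: HNO3 (70%, 1.05 equiv), AcOH, 10–15 °C
Reagents that add atoms: nitric acid, O[N+](=O)[O-]
Why: Electrophilic aromatic nitration goes to C3, the only free position ortho to the phenol (para is blocked by OMe) and meta to the formyl group.

**Step 2**
Reactants: 2 2-hydroxy-5-methoxy-3-nitrobenzaldehyde
Product: 3 2,5-dimethoxy-3-nitrobenzaldehyde
Conditions: MeI, K2CO3, DMF, 50 °C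
Reagents that add atoms: iodomethane, CI
Why: Williamson O-methylation of the acidic o-nitrophenol.

**Step 3**
Reactants: 3 2,5-dimethoxy-3-nitrobenzaldehyde; 4 ethyl (triphenylphosphoranylidene)acetate
Product: 5 ethyl (2E)-3-(2,5-dimethoxy-3-nitrophenyl)prop-2-enoate
Conditions: toluene, 80 °C
Reagents that add atoms: none
Why: Wittig olefination with a stabilised ylide adds C15 and C16 (the alkene geometry is removed in the next step).

**Step 4**
Reactants: 5 ethyl (2E)-3-(2,5-dimethoxy-3-nitrophenyl)prop-2-enoate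
Product: 6 ethyl 3-(2,5-dimethoxy-3-nitrophenyl)propanoate
Conditions: H2 (4 atm), RhCl(PPh3)3 (5 mol %), benzene/EtOH 1:1, 50 °C
Reagents that add atoms: none
Why: Homogeneous hydrogenation with RhCl(PPh3)3 saturates the conjugated alkene while leaving the aromatic nitro group and the ester untouched.

**Step 5**
Reactants: 6 ethyl 3-(2,5-dimethoxy-3-nitrophenyl)propanoate
Product: 7 3-(2,5-dimethoxy-3-nitrophenyl)propanal
Conditions: i-Bu2AlH (1.1 equiv), CH2Cl2, −78 °C; MeOH, then aq. potassium sodium tartrate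
Reagents that add atoms: none
Why: Partial ester reduction stops at the aldehyde because the aluminium hemiacetal is stable at −78 °C; the nitro group is inert at this temperature.

**Step 6**
Reactants: 7 3-(2,5-dimethoxy-3-nitrophenyl)propanal; 8 ethyl 2-[bis(2,2,2-trifluoroethoxy)phosphoryl]propanoate
Product: 10 ethyl (2Z)-5-(2,5-dimethoxy-3-nitrophenyl)-2-methylpent-2-enoate, via potassium phosphonate carbanion 9 (not isolated)
Conditions: 8, KN(SiMe3)2, 18-crown-6, THF, −78 °C; then 7, −78 °C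
Reagents that add atoms: none
Why: Still–Gennari modification of the Horner–Wadsworth–Emmons reaction; fast, irreversible elimination from the kinetic adduct of the trifluoroethyl phosphonate gives the Z-trisubstituted enoate, which fixes the 14Z geometry.

**Step 7**
Reactants: 10 ethyl (2Z)-5-(2,5-dimethoxy-3-nitrophenyl)-2-methylpent-2-enoate
Product: 11 (2Z)-5-(2,5-dimethoxy-3-nitrophenyl)-2-methylpent-2-en-1-ol
Conditions: i-Bu2AlH (2.5 equiv), CH2Cl2, −78 °C; aq. potassium sodium tartrate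
Reagents that add atoms: none
Why: 1,2-Reduction of the enoate to the allylic alcohol with retention of the Z geometry.

**Step 8**
Reactants: 11 (2Z)-5-(2,5-dimethoxy-3-nitrophenyl)-2-methylpent-2-en-1-ol
Product: 12 (2Z)-5-(2,5-dimethoxy-3-nitrophenyl)-2-methylpent-2-enal
Conditions: MnO2 (15 equiv), CH2Cl2, rt; used at once
Reagents that add atoms: none
Why: Neutral allylic oxidation with MnO2 gives the Z-enal without Z-to-E isomerisation.

**Step 9 (key fragment union)**
Reactants: 12 (2Z)-5-(2,5-dimethoxy-3-nitrophenyl)-2-methylpent-2-enal; 13 (4S)-4-benzyl-3-propionyl-1,3-oxazolidin-2-one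
Product: 15 (4S)-4-benzyl-3-[(2S,3S,4Z)-7-(2,5-dimethoxy-3-nitrophenyl)-3-hydroxy-2,4-dimethylhept-4-enoyl]-1,3-oxazolidin-2-one, via dibutylboron Z-enolate 14 (not isolated)
Conditions: 13, Bu2BOTf, i-Pr2NEt, CH2Cl2, 0 °C; then 12, −78 → 0 °C; pH 7 buffer, MeOH, H2O2
Reagents that add atoms: none
Why: Intermolecular Evans syn aldol; the Z boron enolate reacts through a Zimmerman–Traxler chair on the face away from the benzyl group, forming the C12–C13 bond and setting the 12,13-syn pair (2S,3S in the adduct, equal to 12R,13S of the target).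

**Step 10**
Reactants: 15 the aldol adduct
Product: 16 (2S,3S,4Z)-7-(2,5-dimethoxy-3-nitrophenyl)-3-hydroxy-N-methoxy-N,2,4-trimethylhept-4-enamide
Conditions: MeNHOMe·HCl, AlMe3, CH2Cl2, −20 → 0 °C
Reagents that add atoms: N,O-dimethylhydroxylamine hydrochloride, CNOC.Cl
Why: Weinreb transamidation; the aluminium amide, guided by the free β-hydroxyl, attacks the exocyclic carbonyl and releases the auxiliary without epimerising C12.

**Step 11**
Reactants: 16 the Weinreb amide; 17 tert-butyl acetate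
Product: 19 tert-butyl (4S,5S,6Z)-9-(2,5-dimethoxy-3-nitrophenyl)-5-hydroxy-4,6-dimethyl-3-oxonon-6-enoate, via lithium tert-butyl acetate enolate 18 (not isolated)
Conditions: 17 (4 equiv), LiN(SiMe3)2 (4 equiv), THF, −78 °C; then 16, −78 → −20 °C; aq. NH4Cl
Reagents that add atoms: none
Why: Crossed Claisen condensation; the ester enolate is acylated by the Weinreb amide, whose chelated tetrahedral intermediate prevents over-addition, and the excess enolate covers the free hydroxyl.

**Step 12**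
Reactants: 19 the δ-hydroxy-β-keto ester
Product: 20 tert-butyl (3R,4R,5S,6Z)-9-(2,5-dimethoxy-3-nitrophenyl)-3,5-dihydroxy-4,6-dimethylnon-6-enoate
Conditions: Me4N[BH(OAc)3], MeCN/AcOH 1:1, −30 °C
Reagents that add atoms: none
Why: Evans–Saksena hydroxyl-directed reduction; the C13 alkoxy(diacetoxy)borohydride delivers hydride intramolecularly through a chair, giving the 1,3-anti diol and so the 11R centre.

**Step 13**
Reactants: 20 the anti-diol
Product: 21 tert-butyl (3R,4R,5S,6Z)-3,5-bis[(tert-butyldimethylsilyl)oxy]-9-(2,5-dimethoxy-3-nitrophenyl)-4,6-dimethylnon-6-enoate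
Conditions: TBSOTf, 2,6-lutidine, CH2Cl2, −78 → 0 °C
Reagents that add atoms: tert-butyldimethylsilyl trifluoromethanesulfonate, CC(C)(C)[Si](C)(C)OS(=O)(=O)C(F)(F)F
Why: Silyl triflate with a hindered base silylates both secondary alcohols, including the hindered allylic one.

**Step 14**
Reactants: 21 the bis-silyl ether
Product: 22 tert-butyl (3R,4R,5S,6Z)-9-(3-amino-2,5-dimethoxyphenyl)-3,5-bis[(tert-butyldimethylsilyl)oxy]-4,6-dimethylnon-6-enoate
Conditions: Zn, NH4Cl, THF/MeOH/H2O, rt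
Reagents that add atoms: none
Why: Near-neutral dissolving-metal reduction of the nitro group spares the alkene, the silyl ethers and the tert-butyl ester.

**Step 15**
Reactants: 23 dimethyl (R)-malate
Product: 24 methyl (3R)-3,4-dihydroxybutanoate
Conditions: BH3·SMe2, NaBH4 (5 mol %), THF, 0 °C → rt; MeOH
Reagents that add atoms: none
Why: Hydroxyl-directed chemoselective borane reduction of the ester next to the free hydroxyl (through the cyclic alkoxyborane); the stereocentre is not touched.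

**Step 16**
Reactants: 24 methyl (3R)-3,4-dihydroxybutanoate
Product: 25 methyl (3R)-4-[(tert-butyldiphenylsilyl)oxy]-3-hydroxybutanoate
Conditions: TBDPSCl, imidazole, CH2Cl2, 0 °C
Reagents that add atoms: tert-butyl(chloro)diphenylsilane, CC(C)(C)[Si](Cl)(c1ccccc1)c1ccccc1
Why: The bulky silyl chloride protects the primary alcohol selectively.

**Step 17**
Reactants: 25 the primary silyl ether
Product: 26 methyl (3R)-4-[(tert-butyldiphenylsilyl)oxy]-3-methoxybutanoate
Conditions: Me3OBF4, 1,8-bis(dimethylamino)naphthalene, 4 Å molecular sieves, CH2Cl2, rt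
Reagents that add atoms: trimethyloxonium tetrafluoroborate, C[O+](C)C.F[B-](F)(F)F
Why: Non-basic O-methylation with Meerwein salt avoids β-elimination or retro-aldol cleavage of the β-hydroxy ester.

**Step 18**
Reactants: 26 the methyl ether
Product: 27 methyl (3R)-4-hydroxy-3-methoxybutanoate
Conditions: Bu4NF, AcOH, THF, 0 °C; kept cold and used at once
Reagents that add atoms: none
Why: Acetic-acid-buffered fluoride desilylation frees the primary alcohol; buffering and immediate use suppress γ-lactonisation.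

**Step 19**
Reactants: 27 methyl (3R)-4-hydroxy-3-methoxybutanoate
Product: 28 methyl (3R)-3-methoxy-4-oxobutanoate
Conditions: Dess–Martin periodinane, NaHCO3, CH2Cl2, 0 °C
Reagents that add atoms: none
Why: Buffered Dess–Martin oxidation gives the α-methoxy aldehyde without epimerisation.

**Step 20**
Reactants: 28 methyl (3R)-3-methoxy-4-oxobutanoate
Product: 29 methyl (3R,4E)-5-iodo-3-methoxypent-4-enoate
Conditions: CrCl2 (8 equiv), CHI3 (3 equiv), THF/1,4-dioxane 1:6, 0 °C → rt, dark
Reagents that add atoms: iodoform, IC(I)I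
Why: Takai iodo-olefination; the geminal dichromium species made from iodoform and divalent chromium adds to the aldehyde and eliminates to the E-vinyl iodide under non-basic conditions.

**Step 21**
Reactants: 29 methyl (3R,4E)-5-iodo-3-methoxypent-4-enoate
Product: 30 (3R,4E)-5-iodo-3-methoxypent-4-enoic acid
Conditions: LiOH, THF/H2O, 0 °C; then 1 M HCl
Reagents that add atoms: lithium hydroxide, [Li+].[OH-]
Why: Cold saponification of the methyl ester without β-elimination of methoxide.

**Step 22**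
Reactants: 22 the aniline; 30 (3R,4E)-5-iodo-3-methoxypent-4-enoic acid
Product: 31 tert-butyl (3R,4R,5S,6Z)-3,5-bis[(tert-butyldimethylsilyl)oxy]-9-{3-[(3R,4E)-5-iodo-3-methoxypent-4-enamido]-2,5-dimethoxyphenyl}-4,6-dimethylnon-6-enoate
Conditions: bis(2-oxo-3-oxazolidinyl)phosphinic chloride (BOPCl), i-Pr2NEt, CH2Cl2, 0 °C → rt
Reagents that add atoms: none
Why: Amide coupling through the phosphinic mixed anhydride acylates the hindered, weakly nucleophilic aniline under mild conditions.

**Step 23**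
Reactants: 31 the anilide ester
Product: 32 (3R,4E)-N-{3-[(3Z,5S,6R,7R)-5,7-bis[(tert-butyldimethylsilyl)oxy]-9-hydroxy-4,6-dimethylnon-3-en-1-yl]-2,5-dimethoxyphenyl}-5-iodo-3-methoxypent-4-enamide
Conditions: i-Bu2AlH (5 equiv), CH2Cl2, −78 → −20 °C; aq. potassium sodium tartrate
Reagents that add atoms: none
Why: Hydride reduction of the tert-butyl ester to the primary alcohol; the anilide is first deprotonated to an unreactive aluminium amidate.

**Step 24**
Reactants: 32 the primary alcohol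
Product: 33 (3R,4E)-N-{3-[(3Z,5S,6R,7R)-5,7-bis[(tert-butyldimethylsilyl)oxy]-4,6-dimethyl-9-oxonon-3-en-1-yl]-2,5-dimethoxyphenyl}-5-iodo-3-methoxypent-4-enamide
Conditions: Pr4N[RuO4] (5 mol %), N-methylmorpholine N-oxide, 4 Å molecular sieves, CH2Cl2, rt
Reagents that add atoms: none
Why: Ley–Griffith oxidation is neutral and spares the electron-rich anilide, the vinyl iodide and the silyl ethers.

**Step 25**
Reactants: 33 the C9 aldehyde
Product: 34 (3R,4E)-N-{3-[(3Z,5S,6R,7R,9E)-5,7-bis[(tert-butyldimethylsilyl)oxy]-10-iodo-4,6-dimethyldeca-3,9-dien-1-yl]-2,5-dimethoxyphenyl}-5-iodo-3-methoxypent-4-enamide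
Conditions: CrCl2 (10 equiv), CHI3 (3 equiv), THF/1,4-dioxane 1:6, 0 °C → rt, dark
Reagents that add atoms: iodoform, IC(I)I
Why: Takai iodo-olefination installs the second E-vinyl iodide (C8=C9); the existing vinyl iodide and the amide are inert to divalent chromium without a nickel co-catalyst.

**Step 26**
Reactants: 34 the bis(vinyl iodide); 35 (E)-1,2-bis(tributylstannyl)ethene
Product: 36 the 21-membered macrolactam as its 11,13-bis-O-(tert-butyldimethylsilyl) ether and hydroquinone dimethyl ether (3R,11R,12R,13S; 4E,6E,8E,14Z)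
Conditions: PdCl2(MeCN)2 (20 mol %), i-Pr2NEt, DMF/THF 1:1, 1 mM, rt
Reagents that add atoms: none
Why: Double Stille coupling ("stitching"), first intermolecular and then intramolecular, proceeds with retention of alkene geometry, completes the E,E,E-triene and closes the macrocycle.

**Step 27**
Reactants: 36 the protected macrolactam
Product: 37 the hydroquinone dimethyl ether of the target (free 11,13-diol)
Conditions: HF·pyridine, pyridine, THF, 0 °C → rt
Reagents that add atoms: none
Why: Pyridine-buffered fluoride desilylation removes both silyl ethers without ionising the allylic C3 methyl ether or the C13 allylic alcohol.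

**Step 28**
Reactants: 37 the hydroquinone dimethyl ether of the target
Product: 38 the quinone form of the target (2-acylamino-6-alkyl-1,4-benzoquinone)
Conditions: (NH4)2Ce(NO3)6 (2.5 equiv), MeCN/H2O 2:1, 0 °C, 10 min
Reagents that add atoms: water, O
Why: Oxidative demethylation of the p-dimethoxy anilide by tetravalent cerium (single-electron oxidation, water attack, loss of methanol) is much faster than oxidation of the triene or the alcohols.

**Step 29**
Reactants: 38 the quinone
Product: 39 the target hydroquinone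
Conditions: Na2S2O4, EtOAc/H2O, rt, argon
Reagents that add atoms: none
Why: Dithionite reduces the quinone to the hydroquinone in two electrons without touching any stereocentre or alkene; the product is handled under argon.

## Compound list

1 | 2-hydroxy-5-methoxybenzaldehyde | O=Cc1cc(OC)ccc1O | starting material
2 | 2-hydroxy-5-methoxy-3-nitrobenzaldehyde | O=Cc1cc(OC)cc([N+](=O)[O-])c1O | intermediate
3 | 2,5-dimethoxy-3-nitrobenzaldehyde | O=Cc1cc(OC)cc([N+](=O)[O-])c1OC | intermediate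
4 | ethyl (triphenylphosphoranylidene)acetate | CCOC(=O)C=P(c1ccccc1)(c1ccccc1)c1ccccc1 | starting material
5 | ethyl (2E)-3-(2,5-dimethoxy-3-nitrophenyl)prop-2-enoate | CCOC(=O)/C=C/c1cc(OC)cc([N+](=O)[O-])c1OC | intermediate
6 | ethyl 3-(2,5-dimethoxy-3-nitrophenyl)propanoate | CCOC(=O)CCc1cc(OC)cc([N+](=O)[O-])c1OC | intermediate
7 | 3-(2,5-dimethoxy-3-nitrophenyl)propanal | O=CCCc1cc(OC)cc([N+](=O)[O-])c1OC | intermediate
8 | ethyl 2-[bis(2,2,2-trifluoroethoxy)phosphoryl]propanoate | CCOC(=O)C(C)P(=O)(OCC(F)(F)F)OCC(F)(F)F | starting material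
9 | potassium carbanion of phosphonate 8 | CCOC(=O)[C-](C)P(=O)(OCC(F)(F)F)OCC(F)(F)F.[K+] | intermediate
10 | ethyl (2Z)-5-(2,5-dimethoxy-3-nitrophenyl)-2-methylpent-2-enoate | CCOC(=O)/C(C)=C\CCc1cc(OC)cc([N+](=O)[O-])c1OC | intermediate
11 | (2Z)-5-(2,5-dimethoxy-3-nitrophenyl)-2-methylpent-2-en-1-ol | OC/C(C)=C\CCc1cc(OC)cc([N+](=O)[O-])c1OC | intermediate
12 | (2Z)-5-(2,5-dimethoxy-3-nitrophenyl)-2-methylpent-2-enal | O=C/C(C)=C\CCc1cc(OC)cc([N+](=O)[O-])c1OC | intermediate
13 | (4S)-4-benzyl-3-propionyl-1,3-oxazolidin-2-one | CCC(=O)N1[C@@H](Cc2ccccc2)COC1=O | starting material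
14 | dibutylboron Z-enolate of 13 | C/C=C(\OB(CCCC)CCCC)N1[C@@H](Cc2ccccc2)COC1=O | intermediate
15 | (4S)-4-benzyl-3-[(2S,3S,4Z)-7-(2,5-dimethoxy-3-nitrophenyl)-3-hydroxy-2,4-dimethylhept-4-enoyl]-1,3-oxazolidin-2-one | O=C(N1[C@@H](Cc2ccccc2)COC1=O)[C@@H](C)[C@H](O)/C(C)=C\CCc1cc(OC)cc([N+](=O)[O-])c1OC | intermediate
16 | (2S,3S,4Z)-7-(2,5-dimethoxy-3-nitrophenyl)-3-hydroxy-N-methoxy-N,2,4-trimethylhept-4-enamide | CON(C)C(=O)[C@@H](C)[C@H](O)/C(C)=C\CCc1cc(OC)cc([N+](=O)[O-])c1OC | intermediate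
17 | tert-butyl acetate | CC(=O)OC(C)(C)C | starting material
18 | lithium enolate of tert-butyl acetate | C=C(O[Li])OC(C)(C)C | intermediate
19 | tert-butyl (4S,5S,6Z)-9-(2,5-dimethoxy-3-nitrophenyl)-5-hydroxy-4,6-dimethyl-3-oxonon-6-enoate | CC(C)(C)OC(=O)CC(=O)[C@@H](C)[C@H](O)/C(C)=C\CCc1cc(OC)cc([N+](=O)[O-])c1OC | intermediate
20 | tert-butyl (3R,4R,5S,6Z)-9-(2,5-dimethoxy-3-nitrophenyl)-3,5-dihydroxy-4,6-dimethylnon-6-enoate | CC(C)(C)OC(=O)C[C@@H](O)[C@@H](C)[C@H](O)/C(C)=C\CCc1cc(OC)cc([N+](=O)[O-])c1OC | intermediate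
21 | tert-butyl (3R,4R,5S,6Z)-3,5-bis[(tert-butyldimethylsilyl)oxy]-9-(2,5-dimethoxy-3-nitrophenyl)-4,6-dimethylnon-6-enoate | CC(C)(C)OC(=O)C[C@@H](O[Si](C)(C)C(C)(C)C)[C@@H](C)[C@H](O[Si](C)(C)C(C)(C)C)/C(C)=C\CCc1cc(OC)cc([N+](=O)[O-])c1OC | intermediate
22 | tert-butyl (3R,4R,5S,6Z)-9-(3-amino-2,5-dimethoxyphenyl)-3,5-bis[(tert-butyldimethylsilyl)oxy]-4,6-dimethylnon-6-enoate | CC(C)(C)OC(=O)C[C@@H](O[Si](C)(C)C(C)(C)C)[C@@H](C)[C@H](O[Si](C)(C)C(C)(C)C)/C(C)=C\CCc1cc(OC)cc(N)c1OC | intermediate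
23 | dimethyl (R)-malate | COC(=O)C[C@@H](O)C(=O)OC | starting material
24 | methyl (3R)-3,4-dihydroxybutanoate | COC(=O)C[C@@H](O)CO | intermediate
25 | methyl (3R)-4-[(tert-butyldiphenylsilyl)oxy]-3-hydroxybutanoate | COC(=O)C[C@@H](O)CO[Si](c1ccccc1)(c1ccccc1)C(C)(C)C | intermediate
26 | methyl (3R)-4-[(tert-butyldiphenylsilyl)oxy]-3-methoxybutanoate | COC(=O)C[C@@H](OC)CO[Si](c1ccccc1)(c1ccccc1)C(C)(C)C | intermediate
27 | methyl (3R)-4-hydroxy-3-methoxybutanoate | COC(=O)C[C@@H](OC)CO | intermediate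
28 | methyl (3R)-3-methoxy-4-oxobutanoate | COC(=O)C[C@@H](OC)C=O | intermediate
29 | methyl (3R,4E)-5-iodo-3-methoxypent-4-enoate | COC(=O)C[C@@H](OC)/C=C/I | intermediate
30 | (3R,4E)-5-iodo-3-methoxypent-4-enoic acid | OC(=O)C[C@@H](OC)/C=C/I | intermediate
31 | tert-butyl (3R,4R,5S,6Z)-3,5-bis[(tert-butyldimethylsilyl)oxy]-9-{3-[(3R,4E)-5-iodo-3-methoxypent-4-enamido]-2,5-dimethoxyphenyl}-4,6-dimethylnon-6-enoate | CC(C)(C)OC(=O)C[C@@H](O[Si](C)(C)C(C)(C)C)[C@@H](C)[C@H](O[Si](C)(C)C(C)(C)C)/C(C)=C\CCc1cc(OC)cc(NC(=O)C[C@@H](OC)/C=C/I)c1OC | intermediate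
32 | (3R,4E)-N-{3-[(3Z,5S,6R,7R)-5,7-bis[(tert-butyldimethylsilyl)oxy]-9-hydroxy-4,6-dimethylnon-3-en-1-yl]-2,5-dimethoxyphenyl}-5-iodo-3-methoxypent-4-enamide | OCC[C@@H](O[Si](C)(C)C(C)(C)C)[C@@H](C)[C@H](O[Si](C)(C)C(C)(C)C)/C(C)=C\CCc1cc(OC)cc(NC(=O)C[C@@H](OC)/C=C/I)c1OC | intermediate
33 | (3R,4E)-N-{3-[(3Z,5S,6R,7R)-5,7-bis[(tert-butyldimethylsilyl)oxy]-4,6-dimethyl-9-oxonon-3-en-1-yl]-2,5-dimethoxyphenyl}-5-iodo-3-methoxypent-4-enamide | O=CC[C@@H](O[Si](C)(C)C(C)(C)C)[C@@H](C)[C@H](O[Si](C)(C)C(C)(C)C)/C(C)=C\CCc1cc(OC)cc(NC(=O)C[C@@H](OC)/C=C/I)c1OC | intermediate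
34 | (3R,4E)-N-{3-[(3Z,5S,6R,7R,9E)-5,7-bis[(tert-butyldimethylsilyl)oxy]-10-iodo-4,6-dimethyldeca-3,9-dien-1-yl]-2,5-dimethoxyphenyl}-5-iodo-3-methoxypent-4-enamide | I/C=C/C[C@@H](O[Si](C)(C)C(C)(C)C)[C@@H](C)[C@H](O[Si](C)(C)C(C)(C)C)/C(C)=C\CCc1cc(OC)cc(NC(=O)C[C@@H](OC)/C=C/I)c1OC | intermediate
35 | (E)-1,2-bis(tributylstannyl)ethene | CCCC[Sn](CCCC)(CCCC)/C=C/[Sn](CCCC)(CCCC)CCCC | starting material
36 | 11,13-bis-O-(tert-butyldimethylsilyl) ether of the hydroquinone dimethyl ether of the target (21-membered macrolactam; 3R,11R,12R,13S; 4E,6E,8E,14Z) | CO[C@H]1/C=C/C=C/C=C/C[C@@H](O[Si](C)(C)C(C)(C)C)[C@@H](C)[C@H](O[Si](C)(C)C(C)(C)C)/C(C)=C\CCc2cc(OC)cc(c2OC)NC(=O)C1 | intermediate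
37 | hydroquinone dimethyl ether of the target (free 11,13-diol) | CO[C@H]1/C=C/C=C/C=C/C[C@@H](O)[C@@H](C)[C@H](O)/C(C)=C\CCc2cc(OC)cc(c2OC)NC(=O)C1 | intermediate
38 | quinone form of the target (2-acylamino-6-alkyl-1,4-benzoquinone macrolactam) | CO[C@H]1/C=C/C=C/C=C/C[C@@H](O)[C@@H](C)[C@H](O)/C(C)=C\CCC2=CC(=O)C=C(NC(=O)C1)C2=O | intermediate
39 | CNP0544229.3, the hydroquinone macrolactam (3R,11R,12R,13S; 4E,6E,8E,14Z) | CO[C@H]1/C=C/C=C/C=C/C[C@@H](O)[C@@H](C)[C@H](O)/C(C)=C\CCc2cc(O)cc(c2O)NC(=O)C1 | target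

## Step count and risks

Total steps: 29. Longest linear sequence: 22 steps (steps 1–14, then 22–29); the acid branch (steps 15–21) is 7 steps.

**Three steps most likely to fail**

Step 26, the double Stille macrocyclisation: two C–C bonds and a 21-membered ring must form in one operation at high dilution, and oligomerisation or proto-destannylation can compete. The fallback sets out from aldehyde 33 and does not make the second vinyl iodide. A Horner–Wadsworth–Emmons reaction of 33 with diethyl [(2E)-3-(tributylstannyl)prop-2-en-1-yl]phosphonate (LiN(SiMe3)2, THF, −78 → 0 °C) gives the (6E,8E)-dienyl tributylstannane that still carries the C4–C5 iodoalkene, F1. This is closed by a single intramolecular Stille coupling (Pd2(dba)3, AsPh3, i-Pr2NEt, DMF, 1 mM, rt), which forms C5–C6 and returns to the route at macrolactam 36.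

Step 11, the Claisen condensation on the unprotected β-hydroxy Weinreb amide: the lithium aldolate may undergo retro-aldol cleavage, and the large excess of enolate meets a nitroarene. The fallback sets out from Weinreb amide 16, which is first silylated (Et3SiOTf, 2,6-lutidine, CH2Cl2, −78 °C) to the C13 triethylsilyl ether of the Weinreb amide, F2. Condensation with enolate 18 (now only 2 equiv) gives the triethylsilyl-protected β-keto ester, F3. Brief treatment with HF·pyridine in THF at 0 °C removes the silyl group and returns to the route at β-keto ester 19, ready for the hydroxyl-directed reduction.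

Step 28, the cerium oxidation on the free triene diol: the triene, the allylic alcohols or the acid-labile C3 ether may suffer in the acidic oxidising medium. The fallback sets out from the fully silylated macrolactam 36 and reverses the order of the last operations. Oxidation of 36 with (NH4)2Ce(NO3)6 in MeCN/THF/H2O at 0 °C gives the 11,13-bis-O-(tert-butyldimethylsilyl) quinone, F4. Its silyl groups are then removed with HF·pyridine/pyridine in THF, returning to the route at quinone 38.

## Further compounds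

F1 | step 26 | (3R,4E)-N-{3-[(3Z,5S,6R,7R,9E,11E)-5,7-bis[(tert-butyldimethylsilyl)oxy]-4,6-dimethyl-12-(tributylstannyl)dodeca-3,9,11-trien-1-yl]-2,5-dimethoxyphenyl}-5-iodo-3-methoxypent-4-enamide | CCCC[Sn](CCCC)(CCCC)/C=C/C=C/C[C@@H](O[Si](C)(C)C(C)(C)C)[C@@H](C)[C@H](O[Si](C)(C)C(C)(C)C)/C(C)=C\CCc1cc(OC)cc(NC(=O)C[C@@H](OC)/C=C/I)c1OC
F2 | step 11 | (2S,3S,4Z)-7-(2,5-dimethoxy-3-nitrophenyl)-N-methoxy-N,2,4-trimethyl-3-[(triethylsilyl)oxy]hept-4-enamide | CON(C)C(=O)[C@@H](C)[C@H](O[Si](CC)(CC)CC)/C(C)=C\CCc1cc(OC)cc([N+](=O)[O-])c1OC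
F3 | step 11 | tert-butyl (4S,5S,6Z)-9-(2,5-dimethoxy-3-nitrophenyl)-4,6-dimethyl-3-oxo-5-[(triethylsilyl)oxy]non-6-enoate | CC(C)(C)OC(=O)CC(=O)[C@@H](C)[C@H](O[Si](CC)(CC)CC)/C(C)=C\CCc1cc(OC)cc([N+](=O)[O-])c1OC
F4 | step 28 | 11,13-bis-O-(tert-butyldimethylsilyl) ether of quinone 38 | CO[C@H]1/C=C/C=C/C=C/C[C@@H](O[Si](C)(C)C(C)(C)C)[C@@H](C)[C@H](O[Si](C)(C)C(C)(C)C)/C(C)=C\CCC2=CC(=O)C=C(NC(=O)C1)C2=O
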